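## Retrosynthetic overview

1. Presumed biosynthesis: geranylgeranyl diphosphate closes to an 11-membered prenyl-humulane ring (C10 cation), C8–C10 then closes across the ring (homoallyl → cyclopropylcarbinyl cation) with water capture at C7, and the side chain is oxidised by an ene reaction with O2. The synthesis forms the rings in the same order: 11-membered ring first, three-membered ring last.
2. Last ring event: buffered solvolysis of a macrocyclic C10 mesylate. The E-C7=C8 olefin displaces the leaving group across the ring (11 → 10 + 3 ring contraction), which sets C7, C8 and C10 in one step.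
3. 11-membered ring: B-alkyl Suzuki–Miyaura closure of C2–C3 in an open-chain vinyl / alkenyl iodide.
4. Open chain: an alkenylalanate (Negishi carboalumination of an enynol; C5 from asymmetric propargylation) opens a terminal epoxide (C8–C9). C10 and C11 come from Sharpless epoxidation of geraniol followed by invertive alkynylation at the tertiary epoxide carbon.
5. Side chain: C14 by Shi epoxidation, epoxide → allylic alcohol, then invertive displacement by H2O2.

Assumption: atom labels follow geranylgeranyl numbering (C1–C11 ring carbons, C8/C9/C10 cyclopropane, C12–C17 side chain, C18/C19/C20 methyls on C11/C7/C3); in this numbering the target is 5S,7S,8S,10S,11R,14S with a trans-fused cyclopropane and a 3E olefin.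

## Route

Step 1
Reactants: 1 geraniol
Product: 2 [(2S,3S)-3-methyl-3-(4-methylpent-3-en-1-yl)oxiran-2-yl]methanol
Conditions: Ti(OiPr)4 (5 mol%), L-(+)-diethyl tartrate (6 mol%), t-BuOOH, 4 Å MS, CH2Cl2, −20 °C
Reagents that add atoms: tert-butyl hydroperoxide, CC(C)(C)OO
Why: Sharpless asymmetric epoxidation is directed by the allylic hydroxyl, so only the 2,3-olefin reacts and the L-tartrate sets both epoxide carbons (the later C10 and C11) as 2S,3S.

Step 2
Reactants: 2 (2S,3S)-2,3-epoxygeraniol; 3 ethynyltrimethylsilane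
Product: 6 (2R,3S)-3,7-dimethyl-3-[(trimethylsilyl)ethynyl]oct-6-ene-1,2-diol, via lithium (trimethylsilyl)acetylide 4 (not isolated), via diethyl[(trimethylsilyl)ethynyl]alane 5 (not isolated)
Conditions: 3, n-BuLi, toluene, 0 °C; Et2AlCl; then 2, 0 °C → rt
Reagents that add atoms: none
Why: Alkynylalanes open 2,3-epoxy alcohols at C3 with inversion (aluminium-assisted epoxide alkynylation), which turns the tertiary epoxide carbon into the C11 quaternary stereocentre while the C10–O bond is untouched.

Step 3
Reactants: 6 silylalkynyl diol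
Product: 9 (2R)-2-[(3S)-3,7-dimethyloct-6-en-1-yn-3-yl]oxirane, via primary tosylate 7 (not isolated), via silylated alkynyl epoxide 8 (not isolated)
Conditions: TsCl, Et3N, Bu2SnO (2 mol%), CH2Cl2, 0 °C; then K2CO3, MeOH, rt
Reagents that add atoms: none
Why: Tin-catalysed sulfonylation is selective for the primary hydroxyl, the secondary alkoxide then closes the terminal epoxide by intramolecular Williamson displacement at C9 (C10 keeps its configuration), and the same methanolic carbonate cleaves the C–Si bond.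

Step 4
Reactants: 9 ethynyl epoxide
Product: 10 (2R)-2-[(3S)-3,7-dimethylocta-1,6-dien-3-yl]oxirane
Conditions: H2 (1 atm), Pd/CaCO3 poisoned with Pb(OAc)2, quinoline, hexane, rt
Reagents that add atoms: none
Why: Lindlar semihydrogenation stops at the terminal alkene and leaves the epoxide and the trisubstituted olefin alone.

Step 5
Reactants: 11 but-2-yn-1-ol
Product: 13 (2E)-3-iodobut-2-en-1-ol, via alkenylzirconocene 12 (not isolated)
Conditions: Cp2Zr(H)Cl (2.5 equiv), THF, rt → 40 °C; then I2, 0 °C
Reagents that add atoms: iodine, [I][I]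
Why: Hydrozirconation is a syn addition that under equilibrating conditions (excess reagent) puts zirconium on the methyl-bearing alkyne carbon, and iodinolysis with retention gives the E-iodide with iodine trans to the carbinol carbon.

Step 6
Reactants: 13 (2E)-3-iodobut-2-en-1-ol
Product: 14 (2E)-3-iodobut-2-enal
Conditions: MnO2, CH2Cl2, rt, dark
Reagents that add atoms: none
Why: MnO2 oxidises the allylic alcohol to the enal without touching the C–I bond or the olefin geometry.

Step 7
Reactants: 14 (2E)-3-iodobut-2-enal; 15 allenylboronic acid pinacol ester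
Product: 16 (4S,5E)-6-iodohept-5-en-1-yn-4-ol
Conditions: (S)-TRIP phosphoric acid (5 mol%), 4 Å MS, toluene, −20 °C
Reagents that add atoms: none
Why: Chiral phosphoric acid-catalysed propargylation with the allenylboronate runs through a closed six-membered transition state and sets the carbinol (the later C5) as S under catalyst control, the antipodal acid giving the R alcohol.

Step 8
Reactants: 16 (4S,5E)-6-iodohept-5-en-1-yn-4-ol; 10 vinyl epoxide
Product: 19 (2E,4S,6E,9S,10S)-10-ethenyl-2-iodo-6,10,14-trimethylpentadeca-2,6,13-triene-4,9-diol, via alkenylalane 17 (not isolated), via lithium alkenylalanate 18 (not isolated)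
Conditions: 16, Me3Al (3 equiv), Cp2ZrCl2 (0.25 equiv), CH2Cl2, 0 °C → rt; evaporate; MeLi, hexane/THF, −78 °C; then 10, −78 °C → rt
Reagents that add atoms: trimethylaluminium, C[Al](C)C
Why: Zirconium-catalysed syn-carboalumination of the terminal alkyne (Negishi) installs the C19 methyl and the E-C7=C8 geometry, and the derived alanate opens the epoxide at its CH2 terminus with retention of olefin geometry, so C10 keeps the configuration from step 1.

Step 9
Reactants: 19 open-chain diol
Product: 21 (1S,3E,6S,7E,11S)-4,8,11-trimethyl-11-(4-methylpent-3-en-1-yl)cycloundeca-3,7-diene-1,6-diol, via B-alkyl-9-BBN borane 20 (not isolated)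
Conditions: 9-BBN-H (3.5 equiv), THF, rt; then slow addition to Pd(dppf)Cl2 (15 mol%), AsPh3, Cs2CO3, DMF/THF/H2O, 45 °C, 2 mM
Reagents that add atoms: none
Why: 9-BBN-H hydroborates only the monosubstituted vinyl group, and the intramolecular B-alkyl Suzuki–Miyaura coupling with the E-alkenyl iodide under high dilution closes the 11-membered ring with retention of the C3=C4 geometry.

Step 10
Reactants: 21 macrocyclic diol
Product: 22 (1S,2E,6S,7S,9E)-7-hydroxy-3,6,10-trimethyl-6-(4-methylpent-3-en-1-yl)cycloundeca-2,9-dien-1-yl acetate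
Conditions: Ac2O (1.1 equiv), Et3N, DMAP (5 mol%), CH2Cl2, −40 °C
Reagents that add atoms: acetic anhydride, CC(=O)OC(C)=O
Why: Acylation is selective for the unhindered allylic C5 hydroxyl because the C10 hydroxyl is neopentylic, next to the quaternary C11.

Step 11
Reactants: 22 macrocyclic mono-acetate
Product: 24 (1S,2S,4S,5E,9S,10S)-2-hydroxy-2,6,9-trimethyl-9-(4-methylpent-3-en-1-yl)bicyclo[8.1.0]undec-5-en-4-yl acetate, via C10 mesylate 23 (not isolated)
Conditions: MsCl, Et3N, CH2Cl2, −20 °C; then acetone/H2O (3:1), NaHCO3, 45 °C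
Reagents that add atoms: water, O
Why: Proposed new method: ionisation of the C10 mesylate is assisted across the ring by the C7=C8 π bond (homoallyl → cyclopropylcarbinyl cation), which attacks C10 from the back (inversion) while water adds to C7 anti to the new C8–C10 bond, so the E-olefin and the 10S sulfonate are translated into 7S, 8S, 10S and, provided the ring reacts through the conformer with C7 and C11 anti, a trans ring fusion in an 11 → 10 + 3 ring contraction; the closest known reaction is the buffered solvolysis of cholesteryl tosylate to i-cholesterol (i-steroid rearrangement).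

Step 12
Reactants: 24 cyclopropyl carbinol acetate
Product: 25 (1S,2S,4S,5E,9R,10S)-9-{2-[(2R)-3,3-dimethyloxiran-2-yl]ethyl}-2-hydroxy-2,6,9-trimethylbicyclo[8.1.0]undec-5-en-4-yl acetate
Conditions: D-fructose-derived Shi ketone (30 mol%), KHSO5 (as 2KHSO5·KHSO4·K2SO4), K2CO3, Bu4NHSO4, MeCN/CH2(OMe)2/aq. Na2B4O7 buffer, 0 °C
Reagents that add atoms: potassium peroxymonosulfate, [K+].[O-]S(=O)(=O)OO
Why: The chiral dioxirane (Shi epoxidation) prefers the electron-rich, unhindered side-chain olefin over the ring olefin deactivated by the allylic acetate, and the fructose-derived ketone sets C14 as R by reagent control.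

Step 13
Reactants: 25 side-chain epoxide
Product: 26 (1S,2S,4S,5E,9R,10S)-2-hydroxy-9-[(3R)-3-hydroxy-4-methylpent-4-en-1-yl]-2,6,9-trimethylbicyclo[8.1.0]undec-5-en-4-yl acetate
Conditions: Cp2TiCl2 (2.5 equiv), Mn dust, THF, rt; aq. NaHCO3 work-up
Reagents that add atoms: none
Why: Cp2TiCl (trivalent titanium) opens the epoxide homolytically to the tertiary C15 radical, which is trapped by a second titanium and loses a methyl hydrogen by β-hydride elimination (radical epoxide-to-allylic-alcohol isomerisation), so the isopropenyl carbinol forms with the C14–O bond and its configuration intact.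

Step 14
Reactants: 26 (14R)-allylic alcohol
Product: 28 CNP0302713.3, (1S,2S,4S,5E,9R,10S)-9-[(3S)-3-hydroperoxy-4-methylpent-4-en-1-yl]-2-hydroxy-2,6,9-trimethylbicyclo[8.1.0]undec-5-en-4-yl acetate, via C14 mesylate 27 (not isolated)
Conditions: MsCl, Et3N, CH2Cl2, −40 °C; then anhydrous H2O2 in Et2O (excess), −40 → 0 °C
Reagents that add atoms: hydrogen peroxide, OO
Why: Only the secondary allylic hydroxyl is sulfonylated (the tertiary C7 hydroxyl is inert), and SN2 displacement of the sulfonate by H2O2 inverts C14 from R to the required S hydroperoxide.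

## Compound list

1 | geraniol, (2E)-3,7-dimethylocta-2,6-dien-1-ol | CC(C)=CCC/C(C)=C/CO | starting material
2 | [(2S,3S)-3-methyl-3-(4-methylpent-3-en-1-yl)oxiran-2-yl]methanol | CC(C)=CCC[C@]1(C)O[C@H]1CO | intermediate
3 | ethynyltrimethylsilane | C#C[Si](C)(C)C | starting material
4 | lithium (trimethylsilyl)acetylide | [Li]C#C[Si](C)(C)C | intermediate (not isolated)
5 | diethyl[(trimethylsilyl)ethynyl]alane | CC[Al](CC)C#C[Si](C)(C)C | intermediate (not isolated)
6 | (2R,3S)-3,7-dimethyl-3-[(trimethylsilyl)ethynyl]oct-6-ene-1,2-diol | OC[C@H](O)[C@@](C)(CCC=C(C)C)C#C[Si](C)(C)C | intermediate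
7 | (2R,3S)-2-hydroxy-3,7-dimethyl-3-[(trimethylsilyl)ethynyl]oct-6-en-1-yl 4-methylbenzenesulfonate | Cc1ccc(cc1)S(=O)(=O)OC[C@H](O)[C@@](C)(CCC=C(C)C)C#C[Si](C)(C)C | intermediate (not isolated)
8 | (2R)-2-[(3S)-3,7-dimethyl-1-(trimethylsilyl)oct-6-en-1-yn-3-yl]oxirane | C1O[C@@H]1[C@@](C)(CCC=C(C)C)C#C[Si](C)(C)C | intermediate (not isolated)
9 | (2R)-2-[(3S)-3,7-dimethyloct-6-en-1-yn-3-yl]oxirane | C1O[C@@H]1[C@@](C)(CCC=C(C)C)C#C | intermediate
10 | (2R)-2-[(3S)-3,7-dimethylocta-1,6-dien-3-yl]oxirane | C1O[C@@H]1[C@@](C)(CCC=C(C)C)C=C | intermediate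
11 | but-2-yn-1-ol | CC#CCO | starting material
12 | (E)-alkenylzirconocene: but-2-en-1-ol carrying ZrCp2Cl on C3 (trans to CH2O) and on oxygen | C/C(=C\CO[Zr](Cl)(C1C=CC=C1)C1C=CC=C1)[Zr](Cl)(C1C=CC=C1)C1C=CC=C1 | intermediate (not isolated)
13 | (2E)-3-iodobut-2-en-1-ol | C/C(I)=C\CO | intermediate
14 | (2E)-3-iodobut-2-enal | C/C(I)=C\C=O | intermediate
15 | allenylboronic acid pinacol ester, 4,4,5,5-tetramethyl-2-(propa-1,2-dien-1-yl)-1,3,2-dioxaborolane | C=C=CB1OC(C)(C)C(C)(C)O1 | starting material
16 | (4S,5E)-6-iodohept-5-en-1-yn-4-ol | C/C(I)=C\[C@@H](O)CC#C | intermediate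
17 | alkenylalane: (1E,4S,5E)-6-iodo-2-methylhepta-1,5-diene with AlMe2 on C1 and OAlMe2 on C4 | C/C(I)=C\[C@@H](O[Al](C)C)C/C(C)=C/[Al](C)C | intermediate (not isolated)
18 | lithium alkenyl(trimethyl)alanate derived from 17 | [Li+].C/C(I)=C\[C@@H](O[Al](C)C)C/C(C)=C/[Al-](C)(C)C | intermediate (not isolated)
19 | (2E,4S,6E,9S,10S)-10-ethenyl-2-iodo-6,10,14-trimethylpentadeca-2,6,13-triene-4,9-diol | C/C(I)=C\[C@@H](O)C/C(C)=C/C[C@H](O)[C@@](C)(CCC=C(C)C)C=C | intermediate
20 | B-alkyl-9-BBN borane: 19 with the ethenyl group converted into CH2CH2–B(9-BBN) | C/C(I)=C\[C@@H](O)C/C(C)=C/C[C@H](O)[C@@](C)(CCC=C(C)C)CCB1C2CCCC1CCC2 | intermediate (not isolated)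
21 | (1S,3E,6S,7E,11S)-4,8,11-trimethyl-11-(4-methylpent-3-en-1-yl)cycloundeca-3,7-diene-1,6-diol | CC(C)=CCC[C@@]1(C)CC/C(C)=C/[C@@H](O)C/C(C)=C/C[C@@H]1O | intermediate
22 | (1S,2E,6S,7S,9E)-7-hydroxy-3,6,10-trimethyl-6-(4-methylpent-3-en-1-yl)cycloundeca-2,9-dien-1-yl acetate | CC(C)=CCC[C@@]1(C)CC/C(C)=C/[C@@H](OC(C)=O)C/C(C)=C/C[C@@H]1O | intermediate
23 | (1S,2E,6S,7S,9E)-3,6,10-trimethyl-6-(4-methylpent-3-en-1-yl)-7-[(methylsulfonyl)oxy]cycloundeca-2,9-dien-1-yl acetate | CC(C)=CCC[C@@]1(C)CC/C(C)=C/[C@@H](OC(C)=O)C/C(C)=C/C[C@@H]1OS(C)(=O)=O | intermediate (not isolated)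
24 | (1S,2S,4S,5E,9S,10S)-2-hydroxy-2,6,9-trimethyl-9-(4-methylpent-3-en-1-yl)bicyclo[8.1.0]undec-5-en-4-yl acetate | CC(C)=CCC[C@@]1(C)CC/C(C)=C/[C@@H](OC(C)=O)C[C@](C)(O)[C@H]2C[C@@H]21 | intermediate
25 | (1S,2S,4S,5E,9R,10S)-9-{2-[(2R)-3,3-dimethyloxiran-2-yl]ethyl}-2-hydroxy-2,6,9-trimethylbicyclo[8.1.0]undec-5-en-4-yl acetate | CC1(C)O[C@@H]1CC[C@@]2(C)CC/C(C)=C/[C@@H](OC(C)=O)C[C@](C)(O)[C@H]3C[C@@H]32 | intermediate
26 | (1S,2S,4S,5E,9R,10S)-2-hydroxy-9-[(3R)-3-hydroxy-4-methylpent-4-en-1-yl]-2,6,9-trimethylbicyclo[8.1.0]undec-5-en-4-yl acetate | C=C(C)[C@@H](CC[C@@]1(C)CC/C(C)=C/[C@@H](OC(C)=O)C[C@](C)(O)[C@H]2C[C@@H]21)O | intermediate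
27 | (1S,2S,4S,5E,9R,10S)-2-hydroxy-2,6,9-trimethyl-9-{(3R)-4-methyl-3-[(methylsulfonyl)oxy]pent-4-en-1-yl}bicyclo[8.1.0]undec-5-en-4-yl acetate | C=C(C)[C@@H](CC[C@@]1(C)CC/C(C)=C/[C@@H](OC(C)=O)C[C@](C)(O)[C@H]2C[C@@H]21)OS(C)(=O)=O | intermediate (not isolated)
28 | CNP0302713.3, (1S,2S,4S,5E,9R,10S)-9-[(3S)-3-hydroperoxy-4-methylpent-4-en-1-yl]-2-hydroxy-2,6,9-trimethylbicyclo[8.1.0]undec-5-en-4-yl acetate | C=C(C)[C@H](CC[C@@]1(C)CC/C(C)=C/[C@@H](OC(C)=O)C[C@](C)(O)[C@H]2C[C@@H]21)OO | target

## Step count and risks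

Total step count: 14. Longest linear sequence: 11 steps (geraniol → 28 through steps 1–4 and 8–14; the but-2-yn-1-ol branch is 10).

The three steps most likely to fail:

Step 11, the transannular ring contraction, is the most exposed. The C10 cation can also be captured by the side-chain C14=C15 olefin (five-membered ring), by C3=C4 (six-membered ring) or by a 1,2-shift from C11. The cis-fused cyclopropane can form from the other ring conformer, and the C5 acetate can migrate to C7 through an acetoxonium ion. The fallback sets out from 19 and comes back at 24; it runs the same cationic C8–C10 closure on the open chain, where no ring has to contract, and closes the large ring afterwards. Selective acetylation of 19 (Ac2O, Et3N, DMAP, −40 °C) gives the open-chain C5 acetate F1. Mesylation gives the C10 mesylate F2, and buffered hydrolysis (acetone/H2O, NaHCO3) gives the open-chain trans-cyclopropyl carbinol F3. Hydroboration with 9-BBN-H gives the borane F4, whose B-alkyl Suzuki–Miyaura closure (Pd(dppf)Cl2, AsPh3, Cs2CO3, high dilution) forms the 10-membered ring of 24 directly.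

Step 9, the closure of a strained 11-membered ring by B-alkyl Suzuki coupling, may give oligomers, protodeboronation or β-hydride elimination instead. The fallback sets out from 19 (through borane 20) and comes back at 21; it keeps the C2–C3 disconnection but changes the bond-forming manifold. Iodinolysis of 20 (I2, NaOMe) gives the primary alkyl iodide F5. The ring is then closed by nickel-catalysed reductive cross-electrophile coupling of the alkyl iodide with the alkenyl iodide (NiBr2(dme), 4,4′-di-tert-butyl-2,2′-bipyridine, Zn, DMA, high dilution), which does not depend on boron-to-palladium transmetallation.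

Step 14, the displacement of a secondary allylic mesylate by H2O2, can leak to SN2′ attack at the methylene terminus (primary hydroperoxide), to ionisation with loss of stereochemical integrity, or to elimination. The fallback sets out from 24 and goes straight to 28 by the presumed biosynthetic oxidation: a Schenck ene reaction of the side-chain olefin with singlet oxygen (O2, tetraphenylporphyrin, visible light, CH2Cl2, 0 °C). It needs no new intermediate, but it also gives the tertiary hydroperoxide regioisomer and both C14 epimers, so 28 has to be separated by HPLC.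

Further compounds
F1 | step 11 | (2E,4S,6E,9S,10S)-10-ethenyl-9-hydroxy-2-iodo-6,10,14-trimethylpentadeca-2,6,13-trien-4-yl acetate | C/C(I)=C\[C@@H](OC(C)=O)C/C(C)=C/C[C@H](O)[C@@](C)(CCC=C(C)C)C=C
F2 | step 11 | (2E,4S,6E,9S,10S)-10-ethenyl-2-iodo-6,10,14-trimethyl-9-[(methylsulfonyl)oxy]pentadeca-2,6,13-trien-4-yl acetate | C/C(I)=C\[C@@H](OC(C)=O)C/C(C)=C/C[C@H](OS(C)(=O)=O)[C@@](C)(CCC=C(C)C)C=C
F3 | step 11 | open-chain trans-cyclopropyl carbinol: (2E,4S,6S)-6-{(1S,2S)-2-[(3S)-3,7-dimethylocta-1,6-dien-3-yl]cyclopropyl}-6-hydroxy-2-iodohept-2-en-4-yl acetate | C/C(I)=C\[C@@H](OC(C)=O)C[C@](C)(O)[C@H]1C[C@@H]1[C@@](C)(CCC=C(C)C)C=C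
F4 | step 11 | B-alkyl-9-BBN borane of F3 (boron on the terminal carbon of the former ethenyl group) | C/C(I)=C\[C@@H](OC(C)=O)C[C@](C)(O)[C@H]1C[C@@H]1[C@@](C)(CCC=C(C)C)CCB1C2CCCC1CCC2
F5 | step 9 | (2E,4S,6E,9S,10S)-2-iodo-10-(2-iodoethyl)-6,10,14-trimethylpentadeca-2,6,13-triene-4,9-diol | C/C(I)=C\[C@@H](O)C/C(C)=C/C[C@H](O)[C@@](C)(CCC=C(C)C)CCI
F0 | step 14 | none | none
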